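## Retrosynthetic overview
1. 22 ⇐ 20 ⇐ 19 ⇐ 17: the acid comes from its methyl ester. The C3 ethyl group and the C2=C3 alkene come from a C3 ketone through its kinetic enol triflate.
2. 17 ⇐ 16 ⇐ 15: one intramolecular Diels–Alder reaction forms C3a–C7a and C4–C5. It relays the single C1 centre to C3a, C4, C5 and C7a.
3. 15 ⇐ 10: the tetraene is grown from a latent C7a aldehyde (a lactol) by three E-selective olefinations.
4. 10 ⇐ 9 ⇐ 5 + 4 (key bond C2–C3): a chiral-pool ester homoenolate (nucleophilic β-carbon) adds to the aldehyde carbon of 4. The resulting dissonant 1,4-O,O pattern is trapped as a γ-lactone.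
5. Ring order: a temporary lactone is made first and opened in step 4. The six- and five-membered carbocycles then close together in step 6.

Assumption: the indene numbering of the target (C1–C7a, C8 = carboxyl carbon) is used for all intermediates, and the carbinol carbon that becomes C3 is carried as an epimer mixture (8–16) because step 7 makes it planar.

## Route

Step 1
Reactants: 1 2,2-dimethoxyacetaldehyde; 2 methyl 2-(triphenyl-λ5-phosphanylidene)propanoate
Product: 4 methyl (E)-2-methyl-4-oxobut-2-enoate, via dimethyl acetal ester 3 (not isolated)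
Conditions: CH2Cl2, rt; then 1 M HCl, THF, rt
Reagents that add atoms: water, O
Why: Wittig olefination with a stabilised ylide gives the (E)-enoate (ester trans to the acetal carbon) and acid-catalysed acetal hydrolysis then frees the aldehyde, so the dienophile geometry is fixed here and no stereocentre is formed.

Step 2
Reactants: 5 methyl (S)-3-bromo-2-methylpropanoate; 4 methyl (E)-2-methyl-4-oxobut-2-enoate
Product: 9 methyl (E)-2-methyl-3-[(4R)-4-methyl-5-oxooxolan-2-yl]prop-2-enoate, via zinc homoenolate 6 (not isolated), via titanium homoenolate 7 (not isolated), via hydroxy diester 8 (not isolated)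
Conditions: Zn, LiCl, THF, 40 °C; ClTi(OiPr)3, CH2Cl2, −40 °C; 4, −40 to 0 °C; aq NH4Cl; then TsOH·H2O (cat.), CH2Cl2, rt
Reagents that add atoms: none
Why: Homoaldol addition: zinc insertion turns the ester β-carbon (C2, normally electrophilic) into a homoenolate, transmetalation gives a carbonyl-selective alkyltitanium that adds 1,2 to the aldehyde carbon of 4 (C3, also electrophilic) rather than to its doubly activated alkene, and acid-catalysed lactonisation traps the 1,4-dioxygenated product, while the C1 methyl centre is carried unchanged from 5 and the new C3 carbinol centre is left uncontrolled.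

Step 3
Reactants: 9 methyl (E)-2-methyl-3-[(4R)-4-methyl-5-oxooxolan-2-yl]prop-2-enoate
Product: 10 methyl (E)-3-[(4R)-5-hydroxy-4-methyloxolan-2-yl]-2-methylprop-2-enoate
Conditions: i-Bu2AlH (1.05 equiv), CH2Cl2, −78 °C; aq Rochelle salt
Reagents that add atoms: none
Why: Partial lactone reduction stops at the stable aluminium lactolate, and the unconjugated lactone carbonyl reacts much faster than the conjugated α-branched methyl ester, so C1 is untouched.

Step 4
Reactants: 10 methyl (E)-3-[(4R)-5-hydroxy-4-methyloxolan-2-yl]-2-methylprop-2-enoate; 11 2-(triphenyl-λ5-phosphanylidene)propanal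
Product: 12 methyl (2E,6R,7E)-4-hydroxy-2,6,8-trimethyl-9-oxonona-2,7-dienoate
Conditions: toluene, 90 °C
Reagents that add atoms: none
Why: Wittig olefination of the open hydroxy-aldehyde tautomer of the lactol with a stabilised formyl ylide gives the (E)-trisubstituted C7a=C7 enal under essentially neutral conditions that do not epimerise C1.

Step 5
Reactants: 12 methyl (2E,6R,7E)-4-hydroxy-2,6,8-trimethyl-9-oxonona-2,7-dienoate; 11 2-(triphenyl-λ5-phosphanylidene)propanal
Product: 13 methyl (2E,6R,7E,9E)-4-hydroxy-2,6,8,10-tetramethyl-11-oxoundeca-2,7,9-trienoate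
Conditions: toluene, 110 °C
Reagents that add atoms: none
Why: A second Wittig homologation with the same stabilised ylide adds the C6=C5 unit as the (E)-alkene, and the dienal product is much less reactive than 12, so over-homologation stays minor.

Step 6
Reactants: 13 methyl (2E,6R,7E,9E)-4-hydroxy-2,6,8,10-tetramethyl-11-oxoundeca-2,7,9-trienoate; 14 diethyl [(E)-3-phenylprop-2-enyl]phosphonate
Product: 16 methyl (1R,3aS,4R,5S,7aS)-3-hydroxy-1,4,5,7-tetramethyl-5-[(1E,3E)-4-phenylbuta-1,3-dien-1-yl]-2,3,3a,4,5,7a-hexahydro-1H-indene-4-carboxylate, via pentaenoate 15 (not isolated)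
Conditions: 14, LiN(SiMe3)2 (2.2 equiv each), THF, −78 to 0 °C; aq NH4Cl; then toluene, BHT, 110 °C
Reagents that add atoms: none
Why: E-selective Horner–Wadsworth–Emmons olefination completes the tetraene, which on heating undergoes the intramolecular Diels–Alder reaction through the ester-endo, tether-anti transition state on the diene face fixed by A(1,3) strain between C1–H and the C7 methyl group, so the (E)-dienophile and (E,E)-diene geometries set C3a, C4, C5 and C7a (trans ring fusion, ester cis to the dienyl chain, C1 methyl cis to C7a–H).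

Step 7
Reactants: 16 the C3 alcohol from step 6
Product: 17 methyl (1R,3aS,4R,5S,7aS)-1,4,5,7-tetramethyl-3-oxo-5-[(1E,3E)-4-phenylbuta-1,3-dien-1-yl]-2,3,3a,4,5,7a-hexahydro-1H-indene-4-carboxylate
Conditions: Dess–Martin periodinane, CH2Cl2, 0 °C to rt
Reagents that add atoms: none
Why: Dess–Martin oxidation converts both C3 epimers into one ketone under non-basic conditions that leave the epimerisable C3a centre of the trans-hydrindanone intact.

Step 8
Reactants: 17 the C3 ketone from step 7
Product: 19 methyl (1S,3aS,4R,5S,7aS)-1,4,5,7-tetramethyl-5-[(1E,3E)-4-phenylbuta-1,3-dien-1-yl]-3-(trifluoromethylsulfonyloxy)-3a,4,5,7a-tetrahydro-1H-indene-4-carboxylate, via potassium enolate 18 (not isolated)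
Conditions: KN(SiMe3)2, THF, −78 °C; PhNTf2, −78 to 0 °C
Reagents that add atoms: N-phenylbis(trifluoromethanesulfonimide), O=S(=O)(N(c1ccccc1)S(=O)(=O)C(F)(F)F)C(F)(F)F
Why: Kinetic enolisation with a bulky amide base removes a C2 methylene proton rather than the hindered tertiary C3a–H next to quaternary C4, and O-sulfonylation fixes the C2=C3 double bond as the enol triflate without moving any stereocentre (the descriptor at C1 changes only through CIP priorities).

Step 9
Reactants: 19 the enol triflate from step 8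
Product: 20 methyl (1R,3aR,4R,5S,7aS)-3-ethyl-1,4,5,7-tetramethyl-5-[(1E,3E)-4-phenylbuta-1,3-dien-1-yl]-3a,4,5,7a-tetrahydro-1H-indene-4-carboxylate
Conditions: EtMgBr, Fe(acac)3 (5 mol %), THF/NMP, −30 °C
Reagents that add atoms: ethylmagnesium bromide, CC[Mg]Br
Why: Iron-catalysed Kumada-type cross-coupling of an alkenyl triflate with an alkyl Grignard reagent is faster than attack on the doubly neopentyl ester and replaces OTf by ethyl at the fixed ring alkene.

Step 10
Reactants: 20 the methyl ester from step 9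
Product: 22 22-nor-zyggomphic acid B, via sodium carboxylate 21 (not isolated)
Conditions: NaSEt, DMF, 90 °C; then 1 M HCl, 0 °C
Reagents that add atoms: none
Why: SN2 dealkylation by thiolate attacks the unhindered O-methyl carbon, so the shielded carbonyl need not be approached and the alkenes never see strong acid, and brief acidification gives the free acid with all five stereocentres unchanged.

## Compound list
1 | 2,2-dimethoxyacetaldehyde | COC(OC)C=O | starting material
2 | methyl 2-(triphenyl-λ5-phosphanylidene)propanoate | COC(=O)C(C)=P(c1ccccc1)(c1ccccc1)c1ccccc1 | starting material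
3 | methyl (E)-4,4-dimethoxy-2-methylbut-2-enoate | COC(=O)/C(C)=C/C(OC)OC | intermediate
4 | methyl (E)-2-methyl-4-oxobut-2-enoate | COC(=O)/C(C)=C/C=O | intermediate
5 | methyl (S)-3-bromo-2-methylpropanoate | BrC[C@@H](C)C(=O)OC | starting material
6 | bromo[(2S)-3-methoxy-2-methyl-3-oxopropyl]zinc | Br[Zn]C[C@@H](C)C(=O)OC | intermediate
7 | [(2S)-3-methoxy-2-methyl-3-oxopropyl]tri(propan-2-yloxy)titanium | CC(C)O[Ti](OC(C)C)(OC(C)C)C[C@@H](C)C(=O)OC | intermediate
8 | dimethyl (2E,6R)-4-hydroxy-2,6-dimethylhept-2-enedioate (C4 epimers) | COC(=O)/C(C)=C/C(O)C[C@@H](C)C(=O)OC | intermediate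
9 | methyl (E)-2-methyl-3-[(4R)-4-methyl-5-oxooxolan-2-yl]prop-2-enoate (epimers at oxolane C2) | C[C@@H]1CC(/C=C(\C)C(=O)OC)OC1=O | intermediate
10 | methyl (E)-3-[(4R)-5-hydroxy-4-methyloxolan-2-yl]-2-methylprop-2-enoate (epimers at oxolane C2 and C5) | C[C@@H]1CC(/C=C(\C)C(=O)OC)OC1O | intermediate
11 | 2-(triphenyl-λ5-phosphanylidene)propanal | CC(C=O)=P(c1ccccc1)(c1ccccc1)c1ccccc1 | starting material
12 | methyl (2E,6R,7E)-4-hydroxy-2,6,8-trimethyl-9-oxonona-2,7-dienoate (C4 epimers) | COC(=O)/C(C)=C/C(O)C[C@@H](C)/C=C(\C)C=O | intermediate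
13 | methyl (2E,6R,7E,9E)-4-hydroxy-2,6,8,10-tetramethyl-11-oxoundeca-2,7,9-trienoate (C4 epimers) | COC(=O)/C(C)=C/C(O)C[C@@H](C)/C=C(C)/C=C(\C)C=O | intermediate
14 | diethyl [(E)-3-phenylprop-2-enyl]phosphonate | CCOP(=O)(C/C=C/c1ccccc1)OCC | starting material
15 | methyl (2E,6R,7E,9E,11E,13E)-4-hydroxy-2,6,8,10-tetramethyl-14-phenyltetradeca-2,7,9,11,13-pentaenoate (C4 epimers) | COC(=O)/C(C)=C/C(O)C[C@@H](C)/C=C(C)/C=C(C)/C=C/C=C/c1ccccc1 | intermediate
16 | methyl (1R,3aS,4R,5S,7aS)-3-hydroxy-1,4,5,7-tetramethyl-5-[(1E,3E)-4-phenylbuta-1,3-dien-1-yl]-2,3,3a,4,5,7a-hexahydro-1H-indene-4-carboxylate (C3 epimers) | OC1C[C@@H](C)[C@@H]2C(C)=C[C@](C)(/C=C/C=C/c3ccccc3)[C@](C)(C(=O)OC)[C@@H]12 | intermediate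
17 | methyl (1R,3aS,4R,5S,7aS)-1,4,5,7-tetramethyl-3-oxo-5-[(1E,3E)-4-phenylbuta-1,3-dien-1-yl]-2,3,3a,4,5,7a-hexahydro-1H-indene-4-carboxylate | O=C1C[C@@H](C)[C@@H]2C(C)=C[C@](C)(/C=C/C=C/c3ccccc3)[C@](C)(C(=O)OC)[C@@H]12 | intermediate
18 | potassium C2=C3 enolate of 17 (all stereocentres as in 17) | [K+].[O-]C1=C[C@@H](C)[C@@H]2C(C)=C[C@](C)(/C=C/C=C/c3ccccc3)[C@](C)(C(=O)OC)[C@@H]12 | intermediate
19 | methyl (1S,3aS,4R,5S,7aS)-1,4,5,7-tetramethyl-5-[(1E,3E)-4-phenylbuta-1,3-dien-1-yl]-3-(trifluoromethylsulfonyloxy)-3a,4,5,7a-tetrahydro-1H-indene-4-carboxylate | O=S(=O)(OC1=C[C@@H](C)[C@@H]2C(C)=C[C@](C)(/C=C/C=C/c3ccccc3)[C@](C)(C(=O)OC)[C@@H]12)C(F)(F)F | intermediate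
20 | methyl (1R,3aR,4R,5S,7aS)-3-ethyl-1,4,5,7-tetramethyl-5-[(1E,3E)-4-phenylbuta-1,3-dien-1-yl]-3a,4,5,7a-tetrahydro-1H-indene-4-carboxylate | CCC1=C[C@@H](C)[C@@H]2C(C)=C[C@](C)(/C=C/C=C/c3ccccc3)[C@](C)(C(=O)OC)[C@@H]12 | intermediate
21 | sodium salt of 22 | CCC1=C[C@@H](C)[C@@H]2C(C)=C[C@](C)(/C=C/C=C/c3ccccc3)[C@](C)(C(=O)[O-])[C@@H]12.[Na+] | intermediate
22 | 22-nor-zyggomphic acid B, (1R,3aR,4R,5S,7aS)-3-ethyl-1,4,5,7-tetramethyl-5-[(1E,3E)-4-phenylbuta-1,3-dien-1-yl]-3a,4,5,7a-tetrahydro-1H-indene-4-carboxylic acid | CCC1=C[C@@H](C)[C@@H]2C(C)=C[C@](C)(/C=C/C=C/c3ccccc3)[C@](C)(C(=O)O)[C@@H]12 | target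

## Step count and risks
Total step count: 10. Longest linear sequence: 10 steps (1/2 → 4 → 9 → … → 22); the branch from 5 is 9 steps.

**Step 2 (homoaldol on a trifunctional enal).** The metal homoenolate may add in a conjugate sense to 4, or be too sluggish. The fallback sets out from 4 and 6 and comes back at 9. It keeps the β-metallated ester but lets it acylate instead of adding to a carbonyl.
- Pinnick oxidation of 4 (NaClO2, NaH2PO4, 2-methylbut-2-ene) gives (E)-4-methoxy-3-methyl-4-oxobut-2-enoic acid F1.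
- Oxalyl chloride with catalytic DMF gives methyl (E)-4-chloro-2-methyl-4-oxobut-2-enoate F2.
- Pd(PPh3)4-catalysed acylation of 6 with F2 gives dimethyl (2E,6R)-2,6-dimethyl-4-oxohept-2-enedioate F3.
- Luche reduction (NaBH4, CeCl3·7H2O, MeOH, −78 °C) delivers 8, which lactonises to 9.

**Step 6 (cycloaddition building two adjacent quaternary carbons).** The simple enoate may be too unreactive at temperatures the tetraene tolerates. The fallback sets out from 15 (isolated cold after the olefination) and comes back at 17. It replaces thermal activation by an oxidation-triggered cycloaddition. Dess–Martin or MnO2 oxidation of the allylic alcohol gives methyl (2E,6R,7E,9E,11E,13E)-2,6,8,10-tetramethyl-4-oxo-14-phenyltetradeca-2,7,9,11,13-pentaenoate F4. Its keto-ester dienophile is doubly activated and should cyclise at or below room temperature directly to 17, which makes step 7 unnecessary.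

**Step 8 (regioselective enolisation next to an epimerisable ring-fusion carbon).** Proton exchange could scramble C3a or give the C3=C3a enolate. The fallback sets out from 17 and comes back at 20. It uses hydrazone chemistry instead of an enolate.
- 2,4,6-Triisopropylbenzenesulfonyl hydrazide gives methyl (1R,3aS,4R,5S,7aS)-1,4,5,7-tetramethyl-5-[(1E,3E)-4-phenylbuta-1,3-dien-1-yl]-3-[2-(2,4,6-triisopropylphenyl)sulfonylhydrazinylidene]-2,3,3a,4,5,7a-hexahydro-1H-indene-4-carboxylate F5.
- Shapiro fragmentation (n-BuLi, THF/TMEDA, −78 to 0 °C) deprotonates the less hindered C2 and gives the C3 alkenyllithium F6.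
- Iodine turns F6 into methyl (1S,3aS,4R,5S,7aS)-3-iodo-1,4,5,7-tetramethyl-5-[(1E,3E)-4-phenylbuta-1,3-dien-1-yl]-3a,4,5,7a-tetrahydro-1H-indene-4-carboxylate F7.
- Negishi coupling of F7 (EtZnBr, Pd(dppf)Cl2) gives 20.

## Further compounds
F1 | step 2 | (E)-4-methoxy-3-methyl-4-oxobut-2-enoic acid | COC(=O)/C(C)=C/C(=O)O
F2 | step 2 | methyl (E)-4-chloro-2-methyl-4-oxobut-2-enoate | COC(=O)/C(C)=C/C(=O)Cl
F3 | step 2 | dimethyl (2E,6R)-2,6-dimethyl-4-oxohept-2-enedioate | COC(=O)/C(C)=C/C(=O)C[C@@H](C)C(=O)OC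
F4 | step 6 | methyl (2E,6R,7E,9E,11E,13E)-2,6,8,10-tetramethyl-4-oxo-14-phenyltetradeca-2,7,9,11,13-pentaenoate | COC(=O)/C(C)=C/C(=O)C[C@@H](C)/C=C(C)/C=C(C)/C=C/C=C/c1ccccc1
F5 | step 8 | 2,4,6-triisopropylbenzenesulfonylhydrazone of 17 | CC(C)c1cc(C(C)C)c(S(=O)(=O)NN=C2C[C@@H](C)[C@@H]3C(C)=C[C@](C)(/C=C/C=C/c4ccccc4)[C@](C)(C(=O)OC)[C@@H]23)c(C(C)C)c1
F6 | step 8 | C3 alkenyllithium (C2=C3) derived from F5 | [Li]C1=C[C@@H](C)[C@@H]2C(C)=C[C@](C)(/C=C/C=C/c3ccccc3)[C@](C)(C(=O)OC)[C@@H]12
F7 | step 8 | methyl (1S,3aS,4R,5S,7aS)-3-iodo-1,4,5,7-tetramethyl-5-[(1E,3E)-4-phenylbuta-1,3-dien-1-yl]-3a,4,5,7a-tetrahydro-1H-indene-4-carboxylate | IC1=C[C@@H](C)[C@@H]2C(C)=C[C@](C)(/C=C/C=C/c3ccccc3)[C@](C)(C(=O)OC)[C@@H]12
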